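The synthesis is disconnected at the C4–O bond of the γ-lactone ring (O1, C2, C3, C4, C5). C4 is allylic to the C3=C1′ tetradecylidene and to the C5=C6H2 enol-ester methylene. Its oxygen is the carboxylate oxygen of the side-arm acid, so a π-allylpalladium can deliver this bond. In one operation a chiral Pd(0) catalyst ionises a racemic C4 carbonate and the carboxylate attacks C4. This joins the halves and sets C4 as S, and the fragile ketol acid is never activated at its carbonyl. The precursors are the geometrically pure, racemic E-lactone methyl carbonate and the enantiopure (S,Z) O-triethylsilyl ketol acid.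

Key step: step 13

Locants: lactone O1, C2 (C=O), C3, C4, C5; C1′ = alkylidene CH; C6 = exocyclic CH2 on C5; C1″ = carbinol carbon of the side arm.

Remark: the E geometry of the lactone half comes from an SN2′ bromination, not from an α-metallated enoate. Such reagents equilibrate through allenolates and meet aldehydes on the side of the β-hydrogen, which leads to the Z series (used on purpose in step 9).

The ligand's sense of induction in step 13 is not assigned in advance. Because the acid is enantiopure, the C4 epimers are diastereomers, so the sense can be read directly and the ligand enantiomer chosen accordingly.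

Step 1
Reactants: 1 tetradecanal; 2 methyl acrylate
Product: 3 methyl 3-hydroxy-2-methylidenehexadecanoate (racemic)
Conditions: DABCO (1 equiv), methyl acrylate (3 equiv), MeOH, rt, several days
Reagents that add atoms: none
Why: Morita–Baylis–Hillman reaction of an unbranched aliphatic aldehyde with an acrylate, whose racemic carbinol centre is erased in step 2.

Step 2
Reactants: 3 methyl 3-hydroxy-2-methylidenehexadecanoate
Product: 4 methyl (2Z)-2-(bromomethyl)hexadec-2-enoate
Conditions: NBS, Me2S, CH2Cl2, 0 °C → rt
Reagents that add atoms: N-bromosuccinimide, O=C1CCC(=O)N1Br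
Why: Corey–Kim-type activation as an alkoxysulfonium salt and SN2′ attack of bromide (the allylic transposition known for Morita–Baylis–Hillman alcohols) should give the primary bromide with the chain trans to the ester, because allylic strain with the ester is avoided, and this 2Z geometry becomes the E-alkylidene.

Step 3
Reactants: 4 methyl (2Z)-2-(bromomethyl)hexadec-2-enoate
Product: 5 methyl (2E)-2-formylhexadec-2-enoate
Conditions: NMO (anhydrous, 3–4 equiv), 4 Å MS, MeCN, 0 °C → rt
Reagents that add atoms: N-methylmorpholine N-oxide, C[N+]1([O-])CCOCC1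
Why: Amine N-oxide oxidation of an activated primary allylic bromide (Ganem/Kornblum type), in which SN2 attack of the N-oxide oxygen at CH2 and loss of N-methylmorpholine give the aldehyde without touching the alkene, whose chain stays cis to the smaller formyl group.

Step 4
Reactants: 5 methyl (2E)-2-formylhexadec-2-enoate; 6 ethynylmagnesium bromide
Product: 7 methyl (2E)-2-(1-hydroxyprop-2-yn-1-yl)hexadec-2-enoate (racemic)
Conditions: THF, −78 °C; sat. aq NH4Cl
Reagents that add atoms: none
Why: 1,2-Addition of a hard alkynyl Grignard reagent to the aldehyde, which is far more electrophilic than the ester and has no α-hydrogen, gives the future C4 carbinol, deliberately racemic.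

Step 5
Reactants: 7 methyl (2E)-2-(1-hydroxyprop-2-yn-1-yl)hexadec-2-enoate
Product: 8 (2E)-2-(1-hydroxyprop-2-yn-1-yl)hexadec-2-enoic acid (racemic)
Conditions: LiOH, THF–H2O, rt; 1 M HCl to pH 3
Reagents that add atoms: lithium hydroxide, [Li+].[OH-]
Why: Saponification of a methyl ester, safe here because the carbinol C–H is not α to a carbonyl, no retro-aldol path exists (a vinyl anion would have to leave) and the trisubstituted alkene has no way to isomerise.

Step 6
Reactants: 8 (2E)-2-(1-hydroxyprop-2-yn-1-yl)hexadec-2-enoic acid
Product: 9 (3E)-4-hydroxy-5-methylidene-3-tetradecylideneoxolan-2-one (racemic)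
Conditions: AuCl (5 mol %), K2CO3 (10 mol %), MeCN, rt
Reagents that add atoms: none
Why: Gold(I)-catalysed cycloisomerisation of a pent-4-ynoic acid, in which anti attack of the carboxylate on the π-activated terminal alkyne in the 5-exo-dig mode and protodeauration give the 5-methylene lactone.

Step 7
Reactants: 9 (3E)-4-hydroxy-5-methylidene-3-tetradecylideneoxolan-2-one
Product: 10 (3E)-4-(methoxycarbonyloxy)-5-methylidene-3-tetradecylideneoxolan-2-one (racemic)
Conditions: ClCO2Me, pyridine, CH2Cl2, 0 °C
Reagents that add atoms: methyl chloroformate, COC(=O)Cl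
Why: O-Acylation of a secondary allylic alcohol with a chloroformate, in which elimination is excluded because neither C3 nor C5 carries hydrogen.

Step 8
Reactants: 11 hexadec-2-ynoic acid
Product: 12 tert-butyl hexadec-2-ynoate
Conditions: Cl3CC(=NH)Ot-Bu (2 equiv), BF3·OEt2 (cat.), CH2Cl2–cyclohexane, rt
Reagents that add atoms: tert-butyl 2,2,2-trichloroacetimidate, CC(C)(C)OC(=N)C(Cl)(Cl)Cl
Why: Acid-catalysed tert-butyl transfer from the trichloroacetimidate to the carboxylic acid, which avoids nucleophilic catalysts that could add to the ynoate.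

Step 9
Reactants: 12 tert-butyl hexadec-2-ynoate; 13 methacrolein
Product: 15 tert-butyl (2Z)-2-(1-hydroxy-2-methylprop-2-en-1-yl)hexadec-2-enoate (racemic), via tert-butyl (2E)-2-(diisobutylalumanyl)hexadec-2-enoate 14 (not isolated)
Conditions: i-Bu2AlH, HMPA, THF, 0 °C; then 13, 0 °C → rt; aq Rochelle salt
Reagents that add atoms: none
Why: Conjugate syn hydroalumination of the ynoate by the DIBAL-H–HMPA complex, followed by aldol-type 1,2-addition of the α-aluminated enoate to the enal (vinylalumination), should give the 2Z ester because retention at C–Al and attack of the allenolate form on the side of the β-hydrogen lead to the same geometry; the carbinol is racemic.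

Step 10
Reactants: 15 tert-butyl (2Z)-2-(1-hydroxy-2-methylprop-2-en-1-yl)hexadec-2-enoate
Product: 16 tert-butyl (2Z)-2-[(1R)-1-hydroxy-2-methylprop-2-en-1-yl]hexadec-2-enoate
Conditions: Ti(Oi-Pr)4 (0.2 equiv), D-(−)-DIPT (0.26 equiv), t-BuOOH (0.6 equiv, anhydrous), 4 Å MS, CH2Cl2, −20 °C
Reagents that add atoms: none
Why: Sharpless kinetic resolution, in which the D-(−)-tartrate catalyst epoxidises the isopropenyl group of the 1S alcohol faster, the electron-poor enoate is inert, and the recovered 1R alcohol has the spatial arrangement of the (S)-ketol of the target.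

Step 11
Reactants: 16 tert-butyl (2Z)-2-[(1R)-1-hydroxy-2-methylprop-2-en-1-yl]hexadec-2-enoate
Product: 18 (2Z)-2-[(1R)-2-methyl-1-(triethylsilyloxy)prop-2-en-1-yl]hexadec-2-enoic acid, via triethylsilyl (2Z)-2-[(1R)-2-methyl-1-(triethylsilyloxy)prop-2-en-1-yl]hexadec-2-enoate 17 (not isolated)
Conditions: Et3SiOTf (3 equiv), 2,6-lutidine (5 equiv), CH2Cl2, 0 °C → rt; then pH 7 buffer–THF
Reagents that add atoms: triethylsilyl trifluoromethanesulfonate, CC[Si](CC)(CC)OS(=O)(=O)C(F)(F)F
Why: Silyl triflate–lutidine silylates the alcohol and converts the tert-butyl ester into the silyl ester with loss of isobutene (known silyl-triflate cleavage of tert-butyl esters), and the labile silyl ester alone is hydrolysed on aqueous work-up, all before any enolisable ketone is present.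

Step 12
Reactants: 18 (2Z)-2-[(1R)-2-methyl-1-(triethylsilyloxy)prop-2-en-1-yl]hexadec-2-enoic acid
Product: 20 (2Z)-2-[(1S)-2-oxo-1-(triethylsilyloxy)propyl]hexadec-2-enoic acid, via the secondary ozonide (2Z)-2-[(S)-(3-methyl-1,2,4-trioxolan-3-yl)(triethylsilyloxy)methyl]hexadec-2-enoic acid 19 (not isolated)
Conditions: O3, CH2Cl2, −78 °C (Sudan Red 7B as end-point indicator); Me2S, −78 °C → rt
Reagents that add atoms: ozone, [O-][O+]=O
Why: Chemoselective ozonolysis (Criegee mechanism), because electrophilic ozone takes the 1,1-disubstituted alkene far faster than the acceptor-substituted trisubstituted one, and the neutral reductive work-up leaves the now enolisable stereocentre untouched (R becomes S only through the change of CIP priorities).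

Step 13
Reactants: 10 (3E)-4-(methoxycarbonyloxy)-5-methylidene-3-tetradecylideneoxolan-2-one (racemic, 1.0 equiv); 20 (2Z)-2-[(1S)-2-oxo-1-(triethylsilyloxy)propyl]hexadec-2-enoic acid (1.2 equiv)
Product: 21 (3E,4S)-5-methylidene-2-oxo-3-tetradecylideneoxolan-4-yl (2Z)-2-[(1S)-2-oxo-1-(triethylsilyloxy)propyl]hexadec-2-enoate
Conditions: [Pd2(dba)3]·CHCl3 (2.5 mol %), trans-N,N′-bis(2-diphenylphosphinobenzoyl)cyclohexane-1,2-diamine (7.5 mol %, the enantiomer that gives the 4S product), degassed CH2Cl2, 0 °C → rt
Reagents that add atoms: none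
Why: Proposed new method: Pd(0) ionises either enantiomer of 10 anti to the carbonate to a cationic 2-acyl π-allyl over C1′–C3–C4, CO2 leaves, the methoxide deprotonates 20, and the carboxylate, present only as the counter-ion, attacks C4 from outside, anti to palladium, to form the C4–O bond; no ring is closed. The closest known reaction types are the palladium-catalysed dynamic kinetic asymmetric substitution of Morita–Baylis–Hillman carbonates by oxygen nucleophiles and the palladium deracemisation of cyclic allylic esters with carboxylates, neither shown on an alkylidene enol lactone. Face exchange should not run through η1 at C1′, since rotation about C3–C1′ changes the face and the syn/anti place of the chain together and would end in the Z-alkylidene; the silent path is the slip over C4 to the second allyl C4–C5–C6 and η1 binding at the unsubstituted C6H2, which changes the face, keeps the chain where step 2 put it and needs only a primary C–Pd bond. The new stereocentre C4 (S) is controlled by the C2-symmetric ligand, which lets the carboxylate reach C4 only in the allyl diastereomer that holds C4 in its open quadrant; if exchange is slow the step degrades to a kinetic resolution with net retention (two inversions), in which (4S)-10 still gives 21. The step needs attack at C4 and not at C1′ or C6: C4 is the one terminus common to both η3 forms, C1′ is shielded by the chain, and the branched preference known for this ligand class with 2-acyl allyls argues against the primary C6, but this regioselectivity is the unproven point. The excess of acid leaves no free methoxide near the enol lactone or the enolisable ketol, and the run is stopped once 10 is consumed because 21 is itself an allylic ester that Pd(0) can re-ionise.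

Step 14
Reactants: 21 O-triethylsilyl ether of the target
Product: 22 (3E,4S)-5-methylidene-2-oxo-3-tetradecylideneoxolan-4-yl (2Z)-2-[(1S)-1-hydroxy-2-oxopropyl]hexadec-2-enoate (target)
Conditions: HF·pyridine, pyridine, THF, 0 °C
Reagents that add atoms: none
Why: Fluoride-mediated cleavage of a triethylsilyl ether with pyridine-buffered HF·pyridine, a weakly acidic medium that spares the enol lactone and the allylic ester and offers no base to epimerise C1″ or move the acyl group.

Compound list
1 | tetradecanal | CCCCCCCCCCCCCC=O | starting material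
2 | methyl acrylate | C=CC(=O)OC | starting material
3 | methyl 3-hydroxy-2-methylidenehexadecanoate (racemic) | C=C(C(=O)OC)C(O)CCCCCCCCCCCCC | intermediate
4 | methyl (2Z)-2-(bromomethyl)hexadec-2-enoate | COC(=O)/C(CBr)=C/CCCCCCCCCCCCC | intermediate
5 | methyl (2E)-2-formylhexadec-2-enoate | COC(=O)/C(C=O)=C/CCCCCCCCCCCCC | intermediate
6 | ethynylmagnesium bromide | C#C[Mg]Br | starting material
7 | methyl (2E)-2-(1-hydroxyprop-2-yn-1-yl)hexadec-2-enoate (racemic) | COC(=O)/C(=C/CCCCCCCCCCCCC)C(O)C#C | intermediate
8 | (2E)-2-(1-hydroxyprop-2-yn-1-yl)hexadec-2-enoic acid (racemic) | OC(=O)/C(=C/CCCCCCCCCCCCC)C(O)C#C | intermediate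
9 | (3E)-4-hydroxy-5-methylidene-3-tetradecylideneoxolan-2-one (racemic) | C=C1OC(=O)/C(=C/CCCCCCCCCCCCC)C1O | intermediate
10 | (3E)-4-(methoxycarbonyloxy)-5-methylidene-3-tetradecylideneoxolan-2-one (racemic) | C=C1OC(=O)/C(=C/CCCCCCCCCCCCC)C1OC(=O)OC | intermediate
11 | hexadec-2-ynoic acid | CCCCCCCCCCCCCC#CC(O)=O | starting material
12 | tert-butyl hexadec-2-ynoate | CCCCCCCCCCCCCC#CC(=O)OC(C)(C)C | intermediate
13 | methacrolein (2-methylprop-2-enal) | C=C(C)C=O | starting material
14 | tert-butyl (2E)-2-(diisobutylalumanyl)hexadec-2-enoate (not isolated) | CCCCCCCCCCCCC/C=C(/[Al](CC(C)C)CC(C)C)C(=O)OC(C)(C)C | intermediate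
15 | tert-butyl (2Z)-2-(1-hydroxy-2-methylprop-2-en-1-yl)hexadec-2-enoate (racemic) | CC(C)(C)OC(=O)/C(=C\CCCCCCCCCCCCC)C(O)C(C)=C | intermediate
16 | tert-butyl (2Z)-2-[(1R)-1-hydroxy-2-methylprop-2-en-1-yl]hexadec-2-enoate | CC(C)(C)OC(=O)/C(=C\CCCCCCCCCCCCC)[C@H](O)C(C)=C | intermediate
17 | triethylsilyl (2Z)-2-[(1R)-2-methyl-1-(triethylsilyloxy)prop-2-en-1-yl]hexadec-2-enoate (not isolated) | CC[Si](CC)(CC)OC(=O)/C(=C\CCCCCCCCCCCCC)[C@H](O[Si](CC)(CC)CC)C(C)=C | intermediate
18 | (2Z)-2-[(1R)-2-methyl-1-(triethylsilyloxy)prop-2-en-1-yl]hexadec-2-enoic acid | OC(=O)/C(=C\CCCCCCCCCCCCC)[C@H](O[Si](CC)(CC)CC)C(C)=C | intermediate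
19 | (2Z)-2-[(S)-(3-methyl-1,2,4-trioxolan-3-yl)(triethylsilyloxy)methyl]hexadec-2-enoic acid (secondary ozonide, ring carbon undefined, not isolated) | OC(=O)/C(=C\CCCCCCCCCCCCC)[C@H](O[Si](CC)(CC)CC)C1(C)OCOO1 | intermediate
20 | (2Z)-2-[(1S)-2-oxo-1-(triethylsilyloxy)propyl]hexadec-2-enoic acid | OC(=O)/C(=C\CCCCCCCCCCCCC)[C@H](O[Si](CC)(CC)CC)C(C)=O | intermediate
21 | (3E,4S)-5-methylidene-2-oxo-3-tetradecylideneoxolan-4-yl (2Z)-2-[(1S)-2-oxo-1-(triethylsilyloxy)propyl]hexadec-2-enoate | C=C1OC(=O)/C(=C/CCCCCCCCCCCCC)[C@@H]1OC(=O)/C(=C\CCCCCCCCCCCCC)[C@H](O[Si](CC)(CC)CC)C(C)=O | intermediate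
22 | (3E,4S)-5-methylidene-2-oxo-3-tetradecylideneoxolan-4-yl (2Z)-2-[(1S)-1-hydroxy-2-oxopropyl]hexadec-2-enoate | C=C1OC(=O)/C(=C/CCCCCCCCCCCCC)[C@@H]1OC(=O)/C(=C\CCCCCCCCCCCCC)[C@H](O)C(C)=O | target

Total step count: 14. Longest linear sequence: 9 steps (steps 1–7, 13, 14); the acid branch has 7 (steps 8–12, 13, 14).

Steps most likely to fail

1. Step 13 (Proposed new method).
- Possible failures: capture of the allyl cation at the primary C6 or at C1′; syn/anti isomerisation of the chain; face exchange slower than attack; re-ionisation of the product.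
- Fallback (known chemistry): it sets out from 9 and 20. Racemic 9 is acylated with 20 by Shiina esterification (2-methyl-6-nitrobenzoic anhydride, Et3N, cat. DMAP, CH2Cl2, 0 °C). This should give 21 together with its C4 epimer, (3E,4R)-5-methylidene-2-oxo-3-tetradecylideneoxolan-4-yl (2Z)-2-[(1S)-2-oxo-1-(triethylsilyloxy)propyl]hexadec-2-enoate F1. The two are diastereomers and are separated by chromatography. The route is rejoined at 21.

2. Step 10.
- Possible failures: slow or poorly discriminating epoxidation, because the carbinol is flanked by two branched sp2 carbons and the ester can bind titanium. This would leave insufficient enantiomeric purity in the recovered alcohol.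
- Fallback: it sets out from 15 and uses a classical resolution. Esterification with (S)-O-methylmandelic acid (DCC, cat. DMAP, CH2Cl2) should give two diastereomeric esters:
  - tert-butyl (2Z)-2-{(1R)-1-[(2S)-2-methoxy-2-phenylacetoxy]-2-methylprop-2-en-1-yl}hexadec-2-enoate F2
  - tert-butyl (2Z)-2-{(1S)-1-[(2S)-2-methoxy-2-phenylacetoxy]-2-methylprop-2-en-1-yl}hexadec-2-enoate F3
- These are separated by chromatography. Methanolysis of the first (K2CO3, MeOH, 0 °C), which the tert-butyl enoate resists, returns the route at 16.

3. Step 3.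
- Possible failures: quaternisation of the bromide by the liberated tertiary amine, and reversible amine addition to the doubly activated alkene of the aldehyde. Either would cost material or alkene geometry.
- Fallback: it sets out from 4 and is amine-free.
  - Displacement with KOAc (DMF, rt) gives methyl (2E)-2-(acetoxymethyl)hexadec-2-enoate F4.
  - Methanolysis (K2CO3, MeOH) gives methyl (2E)-2-(hydroxymethyl)hexadec-2-enoate F5.
  - Allylic oxidation with MnO2 (CH2Cl2, rt) returns the route at 5.

Further compounds
F1 | step 13 | (3E,4R)-5-methylidene-2-oxo-3-tetradecylideneoxolan-4-yl (2Z)-2-[(1S)-2-oxo-1-(triethylsilyloxy)propyl]hexadec-2-enoate | C=C1OC(=O)/C(=C/CCCCCCCCCCCCC)[C@H]1OC(=O)/C(=C\CCCCCCCCCCCCC)[C@H](O[Si](CC)(CC)CC)C(C)=O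
F2 | step 10 | tert-butyl (2Z)-2-{(1R)-1-[(2S)-2-methoxy-2-phenylacetoxy]-2-methylprop-2-en-1-yl}hexadec-2-enoate | CC(C)(C)OC(=O)/C(=C\CCCCCCCCCCCCC)[C@H](OC(=O)[C@@H](OC)c1ccccc1)C(C)=C
F3 | step 10 | tert-butyl (2Z)-2-{(1S)-1-[(2S)-2-methoxy-2-phenylacetoxy]-2-methylprop-2-en-1-yl}hexadec-2-enoate | CC(C)(C)OC(=O)/C(=C\CCCCCCCCCCCCC)[C@@H](OC(=O)[C@@H](OC)c1ccccc1)C(C)=C
F4 | step 3 | methyl (2E)-2-(acetoxymethyl)hexadec-2-enoate | COC(=O)/C(COC(C)=O)=C/CCCCCCCCCCCCC
F5 | step 3 | methyl (2E)-2-(hydroxymethyl)hexadec-2-enoate | COC(=O)/C(CO)=C/CCCCCCCCCCCCC
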